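**Plan**
- Retrosynthetic cuts, in order: (a) remove H2 from C1–C5 and C7–C8, because H-1, H-5 and H-7 share the α face with 4-OH, 6-OH and 10-OH; (b) cut C11–C12 and C11–C13 back to a methyl ester on C7; (c) cut C6–C7 and C9–C10 of the seven-membered ring B.
- Enabling feature: in ring B the carbinol carbons C6 and C10 are 1,4-related, cis, and flank the fusion bond C1–C5. So C10–C1–C5–C6 is the bis-enol (diene) form of a 2-acetylcyclopentanecarbaldehyde, and C7–C8–C9 with C11 on C7 is an ester-bearing vinylcarbene. The event is a formal [4+3]: cyclopropanation followed by Cope ring expansion.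
- Helper: a temporary O–Si–O bridge (a 1,3,2-dioxasilepine ring) holds both enol oxygens inside the diene. It fixes enol regiochemistry and geometry and forces the two C–O bonds cis. Fluoride removes it later.
- Forward order: ring A (C1–C5) by ring contraction of (R)-limonene, then the temporary silepine ring, ring B by the [4+3] event, the side chain, desilylation, hydrogenation.
- Stereochemistry: the limonene centre (C1) sets C4 by anti epoxidation and is then erased. C4 sets C6 and C10 through its blocked OSiEt3 face. The three α hydroxyls set C1, C5 and C7 by directed hydrogenation.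

Key step: step 8

Assumption: guaiane numbering is used. Ring A is C1–C5; ring B is C1, C10, C9, C8, C7, C6, C5; C14 sits on C10, C15 on C4, and C11–C13 form the side chain. α is the face that carries H-1 and H-5 in the target.

Step 1
Reactants: 1 (R)-(+)-limonene
Product: 2 (R)-3-isopropenyl-6-oxoheptanal
Conditions: O3 (1.0 equiv), CH2Cl2/MeOH, −78 °C; then Me2S, −78 °C to rt
Reagents that add atoms: ozone [O-][O+]=O
Why: Chemoselective ozonolysis, in which the electron-richer trisubstituted ring alkene takes up the single equivalent of ozone before the 1,1-disubstituted isopropenyl group and the stereocentre (future C1) is not touched.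

Step 2
Reactants: 2 (R)-3-isopropenyl-6-oxoheptanal
Product: 3 (S)-2-methyl-5-(prop-1-en-2-yl)cyclopent-1-ene-1-carbaldehyde
Conditions: piperidine (cat.), AcOH (cat.), toluene, reflux (Dean–Stark)
Reagents that add atoms: none
Why: Amine-catalysed intramolecular aldol condensation (5-enolexo), in which the aldehyde enamine attacks the methyl ketone and water is lost, a long-used ring contraction of limonene that forms ring A and leaves the stereocentre intact.

Step 3
Reactants: 3 (S)-2-methyl-5-(prop-1-en-2-yl)cyclopent-1-ene-1-carbaldehyde
Product: 4 (1S,2S,5R)-5-methyl-2-(prop-1-en-2-yl)-6-oxabicyclo[3.1.0]hexane-1-carbaldehyde (C4–C5 α-epoxide, trans to the isopropenyl group)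
Conditions: 30% aq H2O2, NaOH (cat.), MeOH, 0 °C
Reagents that add atoms: hydrogen peroxide OO
Why: Weitz–Scheffer nucleophilic epoxidation, in which hydroperoxide adds only to the electron-poor enal C=C and closes the oxirane on the ring face opposite the neighbouring β isopropenyl group, so that C4 is set as (R) with oxygen on the α face.

Step 4
Reactants: 4 (1S,2S,5R)-5-methyl-2-(prop-1-en-2-yl)-6-oxabicyclo[3.1.0]hexane-1-carbaldehyde
Product: 6 (R)-2-acetyl-5-hydroxy-5-methylcyclopent-1-ene-1-carbaldehyde, via epoxy keto aldehyde 5 (not isolated)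
Conditions: O3, CH2Cl2, −78 °C; Me2S, −78 °C to rt; then Et3N (cat.), 0 °C, short contact
Reagents that add atoms: ozone [O-][O+]=O
Why: Ozonolysis unmasks the methyl ketone and its C1 enolate opens the β,γ-epoxide by E1cB elimination (the known epoxy ketone to γ-hydroxy enone isomerisation), in which the C4–O bond is not broken, so C4 stays (R) while the now redundant C1 centre is erased.

Step 5
Reactants: 6 (R)-2-acetyl-5-hydroxy-5-methylcyclopent-1-ene-1-carbaldehyde
Product: 7 (R)-2-acetyl-5-methyl-5-(triethylsilyloxy)cyclopent-1-ene-1-carbaldehyde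
Conditions: Et3SiOTf, 2,6-lutidine, CH2Cl2, −78 to 0 °C
Reagents that add atoms: triethylsilyl triflate CC[Si](CC)(CC)OS(=O)(=O)C(F)(F)F
Why: Silyl triflate silylation of a hindered tertiary alcohol, in which the weak hindered base leaves both carbonyl groups unenolised at low temperature and the new group later shields the α face.

Step 6
Reactants: 7 (R)-2-acetyl-5-methyl-5-(triethylsilyloxy)cyclopent-1-ene-1-carbaldehyde
Product: 8 (7R)-2,2-diisopropyl-4,7-dimethyl-7-(triethylsilyloxy)-6,7-dihydro-5H-cyclopenta[e][1,3,2]dioxasilepine (silylene-bridged Z,Z-bis(enol ether) C10=C1–C5=C6)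
Conditions: Zn dust (activated), iPr2SiCl2, 2,6-lutidine, THF, 0 °C, slow addition of 7; filtration through basic alumina
Reagents that add atoms: dichlorodiisopropylsilane CC(C)[Si](Cl)(Cl)C(C)C
Why: Proposed new method: zinc passes two electrons into the low-lying LUMO of the 2-ene-1,4-dicarbonyl unit, whose carbonyl groups are held cis by ring A (the same electron uptake as in the classical Zn/AcOH reduction of ene-diones), the first O-silylation places a Si–Cl next to the second enolate oxygen, and closure gives the seven-membered bis(silyl enol ether) with both C=C bonds regiodefined and no proton ever put on C1 or C5; the closest known reaction type is the reductive O,O-bis-silylation of quinones and 1,2-diketones by Zn or Mg and chlorosilanes, which with R2SiCl2 gives cyclic enediol silyl ethers; no stereocentre is formed and C4 is untouched.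

Step 7
Reactants: 9 methyl but-3-enoate
Product: 10 methyl 2-diazobut-3-enoate
Conditions: 4-acetamidobenzenesulfonyl azide, DBU, MeCN, 0 °C; used at once as a cold hexane solution
Reagents that add atoms: 4-acetamidobenzenesulfonyl azide CC(=O)Nc1ccc(cc1)S(=O)(=O)N=[N+]=[N-]
Why: Regitz diazo transfer to the dienolate of a β,γ-unsaturated ester, the standard access to vinyldiazoacetates, with immediate use because the parent compound slowly cyclises to a pyrazole.

Step 8
Reactants: 8 (7R)-2,2-diisopropyl-4,7-dimethyl-7-(triethylsilyloxy)-6,7-dihydro-5H-cyclopenta[e][1,3,2]dioxasilepine; 10 methyl 2-diazobut-3-enoate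
Product: 12 methyl 6α,10α-(diisopropylsilanediyldioxy)-4α-(triethylsilyloxy)-12,13-dinorguaia-1(5),7-dien-11-oate, via cis-divinylcyclopropane 11 (not isolated)
Conditions: Rh2(O2CC7H15)4 (1 mol %), hexanes, 60 °C, slow addition of 10 (2 equiv)
Reagents that add atoms: none
Why: Proposed new method: Loss of N2 from 10 at the dirhodium core gives an electrophilic metal-bound vinylcarbene whose carbene carbon (C7) adds to the C5=C6 enol ether of 8 to give the cis-divinylcyclopropane 11, and a strain-driven [3,3] shift (Cope rearrangement) then breaks C5–C7 and joins C9 to C10, so that C6–C7 and C9–C10 arise in one operation. The closest known reaction type is the tandem cyclopropanation/Cope rearrangement (formal [4+3] cycloaddition) of vinyldiazoacetates with 1-silyloxydienes, cyclopentadiene and furans; new here are the silylene-bridged bis(enol ether) as four-carbon partner and the bicyclo[3.3.2] outcome. The three-membered ring closes by a concerted, asynchronous [2+1] addition, and ring B closes by ring expansion of that cyclopropane through the boat-shaped [3,3] transition state, the only one open to a cis-divinylcyclopropane, which gives the Z alkenes C7=C8 and C1=C5. C6 and C10 are set together: both new C–C bonds form on one face of the diene and the O–Si–O bridge keeps both oxygens on the inside positions, so they must end cis to each other on the opposite face, while the face itself is chosen by C4, whose OSiEt3 group shields the α face and leaves the CH3-bearing β face open (6α-O, 10α-O). The step needs site selectivity (C5=C6 before C1=C10), secured because C6 is the only H-bearing, sterically open diene terminus and attack there is backed by the vinylogous donor O10, and it needs the vinyl group to end cis to C1, the normal preference of donor/acceptor carbenes, whose ester turns away from the alkene substituents. A non-polar solvent and a carboxylate catalyst are chosen to disfavour zwitterionic silyl transfer and allylic C–H insertion.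

Step 9
Reactants: 12 methyl 6α,10α-(diisopropylsilanediyldioxy)-4α-(triethylsilyloxy)-12,13-dinorguaia-1(5),7-dien-11-oate
Product: 14 12,13-dichloro-6α,10α-(diisopropylsilanediyldioxy)-4α-(triethylsilyloxy)guaia-1(5),7-dien-11-ol, via chloromethyl ketone 13 (not isolated)
Conditions: ICH2Cl (5 equiv), MeLi·LiBr (4.5 equiv, added last), THF/Et2O, −78 °C; AcOH quench at −78 °C
Reagents that add atoms: chloroiodomethane ClCI
Why: Double 1,2-addition of a lithium carbenoid to an ester, in which chloromethyllithium made by I/Li exchange in the presence of 12 attacks the carbonyl as a hard nucleophile, the adduct collapses to the more electrophilic ketone 13 and this takes a second equivalent, a known route from esters (conjugated ones included) to 1,3-dichloro-2-alkanols; C11 carries two like arms, so no stereocentre arises.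

Step 10
Reactants: 14 12,13-dichloro-6α,10α-(diisopropylsilanediyldioxy)-4α-(triethylsilyloxy)guaia-1(5),7-dien-11-ol
Product: 18 12,13-diacetoxy-6α,10α-(diisopropylsilanediyldioxy)-4α-(triethylsilyloxy)guaia-1(5),7-dien-11-ol, via chloromethyl oxirane 15 (not isolated), via acetoxy chlorohydrin 16 (not isolated), via acetoxymethyl oxirane 17 (not isolated)
Conditions: CsOAc (excess), AcOH (buffer), DMF, 80 °C
Reagents that add atoms: cesium acetate CC(=O)[O-].[Cs+]
Why: Neighbouring-group-assisted substitution, in which the tertiary 11-OH closes an oxirane on one CH2Cl arm (15), acetate opens it at the CH2 end by SN2 (16) and the same closure and opening (17) exchanges the second chloride, so that no direct attack on a neopentyl-type carbon is needed, the silyl ethers and alkenes are untouched, and C11 is transiently stereogenic only in 15–17.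

Step 11
Reactants: 18 12,13-diacetoxy-6α,10α-(diisopropylsilanediyldioxy)-4α-(triethylsilyloxy)guaia-1(5),7-dien-11-ol
Product: 19 12,13-diacetoxyguaia-1(5),7-diene-4α,6α,10α,11-tetraol
Conditions: Et3N·3HF, Et3N, THF, rt to 40 °C
Reagents that add atoms: none
Why: Fluoride-mediated Si–O cleavage, in which the nearly neutral amine–HF complex removes the silylene bridge and the triethylsilyl ether without touching the acetates or ionising the allylic carbinols, and no C–O bond is broken, so C4, C6 and C10 keep their configuration.

Step 12
Reactants: 19 12,13-diacetoxyguaia-1(5),7-diene-4α,6α,10α,11-tetraol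
Product: 20 (1R,4R,5S,6S,7R,10R)-12,13-diacetoxyguaiane-4,6,10,11-tetraol (1αH,5αH,7αH; 4α,6α,10α-OH; target CNP0179913.1)
Conditions: H2 (50 bar), [Ir(cod)(PCy3)(py)]PF6 (10 mol %), CH2Cl2, rt
Reagents that add atoms: none
Why: Hydroxyl-directed homogeneous hydrogenation, in which the cationic iridium centre binds the allylic hydroxyls 4-OH, 6-OH and 10-OH, all on the α face next to the tetrasubstituted C1=C5 and trisubstituted C7=C8 bonds, so that both H2 molecules should arrive from α and set H-1, H-5 and H-7, a sense the two β methyl groups C14 and C15 reinforce sterically.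

**Compound list**
1 | (R)-(+)-limonene | CC1=CC[C@@H](CC1)C(C)=C | starting material
2 | (R)-3-isopropenyl-6-oxoheptanal | CC(=O)CC[C@H](CC=O)C(C)=C | intermediate
3 | (S)-2-methyl-5-(prop-1-en-2-yl)cyclopent-1-ene-1-carbaldehyde | CC1=C(C=O)[C@@H](CC1)C(C)=C | intermediate
4 | (1S,2S,5R)-5-methyl-2-(prop-1-en-2-yl)-6-oxabicyclo[3.1.0]hexane-1-carbaldehyde | C[C@@]12CC[C@@H](C(C)=C)[C@]1(C=O)O2 | intermediate
5 | (1S,2R,5R)-2-acetyl-5-methyl-6-oxabicyclo[3.1.0]hexane-1-carbaldehyde (not isolated) | C[C@@]12CC[C@@H](C(C)=O)[C@]1(C=O)O2 | intermediate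
6 | (R)-2-acetyl-5-hydroxy-5-methylcyclopent-1-ene-1-carbaldehyde | CC(=O)C1=C(C=O)[C@](C)(O)CC1 | intermediate
7 | (R)-2-acetyl-5-methyl-5-(triethylsilyloxy)cyclopent-1-ene-1-carbaldehyde | CC(=O)C1=C(C=O)[C@](C)(O[Si](CC)(CC)CC)CC1 | intermediate
8 | (7R)-2,2-diisopropyl-4,7-dimethyl-7-(triethylsilyloxy)-6,7-dihydro-5H-cyclopenta[e][1,3,2]dioxasilepine | CC1=C2CC[C@@](C)(O[Si](CC)(CC)CC)C2=CO[Si](C(C)C)(C(C)C)O1 | intermediate
9 | methyl but-3-enoate | COC(=O)CC=C | starting material
10 | methyl 2-diazobut-3-enoate | COC(=O)C(=[N+]=[N-])C=C | intermediate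
11 | cis-divinylcyclopropane (C5–C6–C7 ring on the β face, vinyl cis to C1, ester cis to C4; not isolated) | COC(=O)[C@@]1(C=C)[C@@H]2O[Si](C(C)C)(C(C)C)OC(C)=C3CC[C@@](C)(O[Si](CC)(CC)CC)[C@@]123 | intermediate
12 | methyl 6α,10α-(diisopropylsilanediyldioxy)-4α-(triethylsilyloxy)-12,13-dinorguaia-1(5),7-dien-11-oate | COC(=O)C1=CC[C@@]2(C)O[Si](C(C)C)(C(C)C)O[C@@H]1C3=C2CC[C@@]3(C)O[Si](CC)(CC)CC | intermediate
13 | C11 chloromethyl ketone of the same core (not isolated) | ClCC(=O)C1=CC[C@@]2(C)O[Si](C(C)C)(C(C)C)O[C@@H]1C3=C2CC[C@@]3(C)O[Si](CC)(CC)CC | intermediate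
14 | 12,13-dichloro-6α,10α-(diisopropylsilanediyldioxy)-4α-(triethylsilyloxy)guaia-1(5),7-dien-11-ol | ClCC(O)(CCl)C1=CC[C@@]2(C)O[Si](C(C)C)(C(C)C)O[C@@H]1C3=C2CC[C@@]3(C)O[Si](CC)(CC)CC | intermediate
15 | 13-chloro-11,12-epoxide of the same core (C11 epimers, not isolated) | ClCC1(CO1)C2=CC[C@@]3(C)O[Si](C(C)C)(C(C)C)O[C@@H]2C4=C3CC[C@@]4(C)O[Si](CC)(CC)CC | intermediate
16 | 12-acetoxy-13-chloro-11-ol of the same core (C11 epimers, not isolated) | CC(=O)OCC(O)(CCl)C1=CC[C@@]2(C)O[Si](C(C)C)(C(C)C)O[C@@H]1C3=C2CC[C@@]3(C)O[Si](CC)(CC)CC | intermediate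
17 | 12-acetoxy-11,13-epoxide of the same core (C11 epimers, not isolated) | CC(=O)OCC1(CO1)C2=CC[C@@]3(C)O[Si](C(C)C)(C(C)C)O[C@@H]2C4=C3CC[C@@]4(C)O[Si](CC)(CC)CC | intermediate
18 | 12,13-diacetoxy-6α,10α-(diisopropylsilanediyldioxy)-4α-(triethylsilyloxy)guaia-1(5),7-dien-11-ol | CC(=O)OCC(O)(COC(C)=O)C1=CC[C@@]2(C)O[Si](C(C)C)(C(C)C)O[C@@H]1C3=C2CC[C@@]3(C)O[Si](CC)(CC)CC | intermediate
19 | 12,13-diacetoxyguaia-1(5),7-diene-4α,6α,10α,11-tetraol | CC(=O)OCC(O)(COC(C)=O)C1=CC[C@@](C)(O)C2=C([C@H]1O)[C@](C)(O)CC2 | intermediate
20 | (1R,4R,5S,6S,7R,10R)-12,13-diacetoxyguaiane-4,6,10,11-tetraol (CNP0179913.1) | CC(=O)OCC(O)(COC(C)=O)[C@@H]1CC[C@@](C)(O)[C@@H]2CC[C@@](C)(O)[C@@H]2[C@H]1O | target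

Total step count: 12. Longest linear sequence: 11 steps (steps 1–6 and 8–12, from 1).

**Steps most likely to fail**

1. Step 8.
 - What may go wrong: the facial bias between CH3 and OSiEt3 at C4 may be poor. The electron-rich bis(enol ether) may react through a zwitterion with silyl transfer. The carbene may insert into the allylic C2–H bonds. The Cope shift may stall in the bridged system.
 - Fallback (known chemistry; ring B is closed by olefin metathesis instead), from 7 back to 12: the α-(methoxycarbonyl)vinylalane made from methyl propiolate with iBu2AlH and N-methylmorpholine N-oxide adds to the aldehyde of 7 to give the Morita–Baylis–Hillman-type carbinol F2. Barbier allylation of the ketone (allyl bromide, In, THF/H2O) gives the allyl acrylate diol F3. Ring-closing metathesis (second-generation Hoveyda–Grubbs catalyst, toluene, 80 °C) joins C7 to C8 and gives the dienediol ester F4. iPr2Si(OTf)2 and 2,6-lutidine can bridge only a cis-6,10-diol, so this last operation protects the diol, sorts out the trans-6,10-diols and returns to 12; any all-β cis-6,10-diol would also be bridged and has to be separated from 12 by chromatography.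

2. Step 6.
 - What may go wrong: the C4 silyloxy group may be lost by β-elimination from the transient enolate. Intermolecular silylation or radical-anion dimerisation may compete with ring closure. ZnCl2 may ionise the allylic silyl ether.
 - Fallback (known chemistry; electron transfer and silylation are separated), from 7 back to 8: conjugate reduction of the ene-dione with Zn in AcOH gives the saturated keto aldehyde F1, a mixture at C1 and C5 that does not matter. Soft double enolisation with iPr2Si(OTf)2 and Et3N in CH2Cl2 at 0 °C then gives 8. In that step, enolisation towards C1 is favoured because it yields the conjugated diene.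

3. Step 12.
 - What may go wrong: uptake at the tetrasubstituted alkene may be slow, and the polyol may deactivate the catalyst by chelation. The secondary allylic alcohol may isomerise to a ketone by a 1,3-hydrogen shift. The doubly allylic C6 carbinol may ionise under acid. Hydrogen may reach C7 from the β face, steered by the freely rotating 11-OH.
 - Fallback (radical hydrogen-atom transfer instead of inner-sphere delivery), from 19 back to 20: Mn(dpm)3 (cat.), PhSiH3, tBuOOH, iPrOH, rt. Here each hydrogen atom should arrive on the α face because the two β methyl groups block the other one, and C7 should settle 6,7-trans. No new compound arises (entry F0).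

**Further compounds**
F1 | step 6 | (5R)-2-acetyl-5-methyl-5-(triethylsilyloxy)cyclopentane-1-carbaldehyde (mixture at ring C-1/C-2 = guaiane C5/C1) | CC(=O)C1CC[C@@](C)(O[Si](CC)(CC)CC)C1C=O
F2 | step 8 | methyl 2-{hydroxy[(5R)-2-acetyl-5-methyl-5-(triethylsilyloxy)cyclopent-1-en-1-yl]methyl}acrylate (6α-OH isomer) | C=C(C(=O)OC)[C@H](O)C1=C(C(C)=O)CC[C@@]1(C)O[Si](CC)(CC)CC
F3 | step 8 | allyl acrylate diol (6α-OH, 10α-OH isomer; C10 bears CH3, OH and allyl) | C=CC[C@@](C)(O)C1=C([C@@H](O)C(=C)C(=O)OC)[C@](C)(O[Si](CC)(CC)CC)CC1
F4 | step 8 | methyl 6α,10α-dihydroxy-4α-(triethylsilyloxy)-12,13-dinorguaia-1(5),7-dien-11-oate | COC(=O)C1=CC[C@@](C)(O)C2=C([C@H]1O)[C@](C)(O[Si](CC)(CC)CC)CC2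
F0 | step 12 | none | none
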